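In a one-step world every electrophile lost would stand as target, but in the green run the target falls while the electrophile goes on falling, so a second step seems to spend target and electrophile together.

| flask | electrophile | free base | protonated nucleophile | remark | time |
|---|---|---|---|---|---|
| blue | 0.0029 M | 8 mM | 0.020 M | run made earlier |  |
| green | 0.025 M | 8 mM | 0.020 M | run made earlier |  |
| red | 0.010 M | 8 mM | 0.022 M | run made earlier |  |
| alpha | 0.0050 M | 8.00 mM | 0.0200 M |  | 30 h |
| epsilon | 0.010 M | 8.00 mM | 0.0200 M |  | 30 h |
| beta | 0.020 M | 8.00 mM | 0.0800 M |  | 30 h |
| theta | 0.015 M | 8.00 mM | 0.0200 M |  | 30 h |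
| zeta | 0.030 M | 8.00 mM | 0.00500 M |  | 30 h |

| run | time / h | target / % | electrophile / % |
|---|---|---|---|
| blue | 5.00 | 36.7 | 62.4 |
| blue | 10.0 | 55.3 | 41.2 |
| blue | 15.0 | 63.9 | 31.5 |
| blue | 20.0 | 71.9 | 23.7 |
| blue | 25.0 | 75.9 | 18.0 |
| blue | 30.0 | 79.7 | 13.1 |
| green | 5.00 | 11.2 | 81.3 |
| green | 10.0 | 11.7 | 79.5 |
| green | 15.0 | 10.3 | 76.1 |
| green | 20.0 | 9.9 | 72.8 |
| green | 25.0 | 8.0 | 73.2 |
| green | 30.0 | 6.5 | 69.6 |
| red | 2.50 | 18.3 | 80.4 |
| red | 5.00 | 27.4 | 71.3 |
| red | 8.00 | 30.1 | 65.2 |
| red | 15.0 | 31.6 | 55.8 |
| red | 30.0 | 28.7 | 46.2 |

(standard deviation of a reading: 1 percentage point)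



* ranking by amount of target, in percent of the electrophile charged, from high to low, at 30 h (alpha / epsilon / beta / theta / zeta)
* the same order at 10 d (alpha / epsilon / beta / theta / zeta)
* the amount of target, in percent of the electrophile charged of the flask you put first, at 30 h
* the amount of target, in percent of the electrophile charged of the flask you put last, at 30 h

The first step adds to both electrophile gone and target present, while the second adds to the first and takes from the other, so their half-sum counts first steps. The green run, charged with 0.025 M, has made 3.74 mM of them at 5.00 h, and 4.61 mM at 30.0 h. But the red run, with less electrophile, reaches 4.12 mM at 30.0 h. Both lie near half the free base charge, 4.00 mM, though the green run slowly leaks past it. Call this the base ceiling: the green and red runs read as if free base were the limiting reagent, while the blue run stays under the ceiling at 2.42 mM.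

Divided by each charge, the ceiling gives 80.0% for alpha, 40.0% for epsilon, 26.7% for theta, 20.0% for beta and 13.3% for zeta. My own reckoning takes that as the ranking at 30 h, with target somewhat below each share.

The forecast, holding that “Total electrophile conversion is therefore capped by the 8 mM base”, gives alpha > epsilon > theta > beta > zeta at 30 h, alpha > beta > epsilon > theta > zeta at 10 d, top 58% and low 1.5%.

The flasks give alpha > epsilon > theta > beta > zeta at 30 h and alpha > epsilon > beta > theta > zeta at 10 d, with top 61.8% and low 3.64%.

    acid set free → by-product carried off (k = 2.30 × 10⁻⁵ /s)
    electrophile + target → side product (k = 5.80 × 10⁻⁴ /M/s)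
    acid set free + free base ⇌ salt of the base, settled at all times (K = 9.30 × 10⁵ /M)
    nucleophile + acid set free ⇌ protonated nucleophile, settled at all times (K = 1.10 × 10⁶ /M)
    electrophile + nucleophile → acid set free + target (k = 0.00570 /M/s)

Each first step draws its nucleophile from the protonated nucleophile, which sets free one acid, and then sets free a second, so free base is used twice over as salt of the base. That joining is the main reason for the target in alpha, which holds 61.8% with it and 4.95% with it taken away. In zeta, where side product counts double, first steps, taken as target plus the side product divided by 2, come to 13.3%, just under its share. The neighbour flask, like zeta but with 0.012 M of electrophile, has a share of 33.3% and stands lower, at 29.6%, with 10% of its free base left.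

(The runs come from a simulation for an exercise; noise was put on by code.)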